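The data are calculated for substances that don't exist.

Count the acid.

| flask | electrophile | free base | protonated nucleophile | protic impurity | remark | time |
|---|---|---|---|---|---|---|
| north-east | 0.017 M | 1 equiv | 1.5 equiv | 3.3 mM | run made earlier |  |
| cedar | 0.011 M | 1.00 equiv | 1.50 equiv | 3.30 mM |  | 8.0 min |
| oak | 0.011 M | 2.00 equiv | 1.50 equiv | 3.30 mM |  | 8.0 min |
| elm | 0.011 M | 4.00 equiv | 1.50 equiv | 3.30 mM |  | 8.0 min |

north-east run (percent of the electrophile charged)

| time / min | electrophile / % | product / % |
|---|---|---|
| 0.250 | 75.3 | 18.3 |
| 0.667 | 57.1 | 30.6 |
| 1.33 | 45.9 | 39.1 |
| 2.00 | 39.9 | 43.4 |
| 3.00 | 34.8 | 46.5 |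

(standard deviation of a reading: 0.3 percentage points)

- no earlier run changes the charge of free base; that part of a forecast is a guess

1. part of the electrophile that has reacted at the end, cedar
2. part of the electrophile that has reacted at the end, oak
3. part of the electrophile that has reacted at the end, elm
4. what raising the equivalents of free base from its lowest to its highest value here does to the part of the electrophile that has reacted (changes below 5 percentage points count as none) (it rises / it falls / no change)

1. We read the north-east run as fraction left. Its apparent pseudo-first-order constant falls from 1.13 min⁻¹ up to 0.250 min to 0.137 min⁻¹ over the last interval.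

2. We suppose that protonated nucleophile must give its acid to free base before it reacts, and that each product sets one more acid free. Product per electrophile lost reads 0.713 at the last reading, so the acid load is 2.21 equiv per electrophile.

3. Cover, free base charged over that acid load, is 0.452 in cedar, 0.904 in oak and 1.81 in elm. Below one, we expect acid to outlast base; above one, we expect free base to remain.

4. Cedar has north-east's cover. Running north-east on at its last constant to 8.0 min leaves 17.6%, so 82.4% reacted; we take that for cedar and expect somewhat less, since the constant was still falling. For oak and elm, whose cover is larger, we expect more reacted than in cedar.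

5. Is one number enough? No: cover says where, not when. North-east's early half-life, 0.611 min, is short against 8.0 min. Cover also counts on enough nucleophile for the electrophile; here 1.50 equiv of protonated nucleophile is charged.

The forecast gave 62%, 92% and 99% for cedar, oak and elm, lower than ours for cedar, and of the reacted part on raising the free base said it rises: “This is a buffer picture that stalls when the base runs out.”

The flasks give 78.5%, 98.2% and 99.2%. Of the reacted part, on raising the free base from 1.00 equiv to 4.00 equiv: it rises, by 21 percentage points.

    electrophile + nucleophile → acid set free + product (k = 1.10 L mol⁻¹ s⁻¹)
    electrophile + protic impurity → quenched substrate (k = 1.90 L mol⁻¹ s⁻¹)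
    nucleophile + acid set free ⇌ protonated nucleophile, settled at all times (K = 33000 L mol⁻¹)
    acid set free + free base ⇌ idle adduct, settled at all times (K = 38.0 L mol⁻¹)
    acid set free + free base ⇌ salt of the base, settled at all times (K = 3.10 × 10⁶ L mol⁻¹)
    nucleophile ⇌ dormant form (K = 0.270, k = 0.00720 s⁻¹)

Elm's cover of 1.81 reckons 44.8% of its free base left, and 43.7% stands there at 8.00 min. At that time in elm the electrophile's half-life by the product step, 1.7 min, is short against 8.0 min, and 0.76% of it remains. In a neighbour flask, elm with 0.380 equiv of protonated nucleophile, we count two acids for each protonated nucleophile, its own and that of its product, so cover is reckoned as 5.26 and 81.0% of the base is reckoned left. That neighbour flask holds 82%, with 36.4% of its electrophile unreacted.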